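**Retrosynthetic overview**

1. The target is traced back to its 2-aza homologue 20 by a nitrogen-deletion ring contraction. In 20 an NH sits between the cyclobutane methine that is shared only with the five-membered ring and the ring CH2, so the future cyclopentane is a piperidine. The feature used: these two sp3 carbons are held 1,5 by the rigid skeleton and the cyclobutane can only be cis-fused, so C–C coupling after loss of N2 must retain configuration.
2. 20 comes from an intramolecular Diels–Alder reaction of the N–CH2-tethered E,E-dienoate 18 onto the cyclohexadiene of a bicyclo[4.2.0]octa-2,4-diene; this closes the aza ring and the ester-bearing cyclohexene B and sets four stereocentres.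
3. Bicyclooctadiene carbamate 15 comes from an allyl cyanate-to-isocyanate [3,3] shift (chirality transfer from O to N) followed by 6π electrocyclisation of the cyclooctatriene (cyclobutane plus cyclohexadiene A).
4. Cyclooctatrienol 9 comes from a copper-catalysed enantioselective anti-SN2′ opening of meso cyclooctatetraene oxide by bis[(E)-dec-8-enyl]zinc, which sets the absolute configuration.
5. Order of ring formation: cyclobutane and cyclohexene A (step 7), then the six-membered aza ring and cyclohexene B (step 10), then the cyclopentane by contraction (step 12).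

Key step: step 12

Remark (assumption): 15 and 18 are written as the bicyclo[4.2.0]octa-2,4-diene diastereomer that cyclises; each is taken to equilibrate by reversible 6π electrocyclisation with its cyclooctatriene valence isomer and, through it, with the diastereomer carrying nitrogen on the convex face, so the whole population can funnel into step 10. The sense of induction in step 5 is assumed to follow that of simple dialkylzincs; otherwise the enantiomeric ligand is used.

**Route**

Step 1
Reactants: 1 dec-9-yn-1-ol
Product: 2 dec-8-yn-1-ol
Conditions: KOtBu (3 equiv), DMSO, rt; aq NH4Cl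
Reagents that add atoms: none
Why: Base-mediated propargyl–allenyl prototropic isomerisation moves the terminal triple bond one position inward to the thermodynamically preferred methyl-capped alkyne while the alkoxide is inert, and no stereocentre is involved.

Step 2
Reactants: 2 dec-8-yn-1-ol
Product: 3 (E)-dec-8-en-1-ol
Conditions: Na, NH3 (l), THF, −33 °C; NH4Cl
Reagents that add atoms: none
Why: Dissolving-metal reduction of a dialkyl alkyne passes through a vinyl radical anion and vinyl anion that relax to the trans geometry before protonation, so the E double bond of the side chain is set here and the isolated alkene is not reduced further.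

Step 3
Reactants: 3 (E)-dec-8-en-1-ol
Product: 4 (E)-10-bromodec-2-ene
Conditions: CBr4, PPh3, CH2Cl2, 0 °C
Reagents that add atoms: carbon tetrabromide, BrC(Br)(Br)Br
Why: Appel bromination converts the primary alcohol through its alkoxyphosphonium salt by SN2 displacement without touching the remote E-alkene.

Step 4
Reactants: 5 cyclooctatetraene
Product: 6 cyclooctatetraene oxide (meso cis-9-oxabicyclo[6.1.0]nona-2,4,6-triene)
Conditions: mCPBA (0.7 equiv), NaHCO3, CH2Cl2, 0 °C to rt
Reagents that add atoms: meta-chloroperoxybenzoic acid, OOC(=O)c1cccc(Cl)c1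
Why: Prilezhaev epoxidation of one of the four equivalent cis double bonds should give the meso cis-epoxide, the peracid being used in deficiency to limit a second epoxidation.

Step 5
Reactants: 4 (E)-10-bromodec-2-ene; 6 cyclooctatetraene oxide
Product: 9 (1R,4R)-4-[(E)-dec-8-enyl]cycloocta-2,5,7-trien-1-ol, via Grignard reagent 7 (not isolated), via dialkylzinc 8 (not isolated)
Conditions: Mg, THF; ZnCl2 (0.5 equiv), then 1,4-dioxane, filtration; 6, Cu(OTf)2 (3 mol %), (R,S,S)-phosphoramidite L1 [(R)-BINOL-derived N,N-bis((S)-1-phenylethyl)phosphoramidite] (6 mol %), toluene, −78 to −10 °C; aq NH4Cl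
Reagents that add atoms: none
Why: Copper-catalysed allylic alkylation of a meso vinyl epoxide with a dialkylzinc in the anti-SN2′ mode, in which the chiral phosphoramidite–copper complex selects one of the two enantiotopic allylic termini and the alkyl group enters anti to the departing oxygen, so that the carbinol centre (the untouched epoxide carbon) and the alkyl-bearing centre trans to it are both fixed.

Step 6
Reactants: 9 (1R,4R)-4-[(E)-dec-8-enyl]cycloocta-2,5,7-trien-1-ol
Product: 11 (1R,4R)-4-[(E)-dec-8-enyl]cycloocta-2,5,7-trienyl carbamate, via trichloroacetylcarbamate 10 (not isolated)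
Conditions: Cl3CC(O)NCO, CH2Cl2, 0 °C; then K2CO3, MeOH–H2O, rt
Reagents that add atoms: trichloroacetyl isocyanate, O=C=NC(=O)C(Cl)(Cl)Cl
Why: Acylation of the secondary alcohol by the isocyanate and mild methanolysis of the trichloroacetyl group should give the primary carbamate without ionising the doubly allylic C–O bond and without touching a stereocentre.

Step 7
Reactants: 11 (1R,4R)-4-[(E)-dec-8-enyl]cycloocta-2,5,7-trienyl carbamate
Product: 15 tert-butyl N-[8-((E)-dec-8-enyl)bicyclo[4.2.0]octa-2,4-dien-7-yl]carbamate (cis ring fusion; NHBoc trans to the side chain and on the cyclobutane face that carries the six-membered ring), via allyl cyanate 12 (not isolated), via isocyanate 13 (not isolated), via cyclooctatrienyl carbamate 14 (not isolated)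
Conditions: (CF3CO)2O, Et3N, CH2Cl2, −78 to 0 °C; LiOtBu, THF, 0 °C to rt; then rt, 12 h
Reagents that add atoms: lithium tert-butoxide, [Li+].CC(C)(C)[O-]
Why: Dehydration of the carbamate to the allyl cyanate triggers the concerted suprafacial [3,3] shift (allyl cyanate-to-isocyanate rearrangement) that places nitrogen on the alkene terminus next to the decenyl-bearing carbon, on the face the oxygen occupied and hence trans to the side chain, toward the terminus that completes a conjugated triene; tert-butoxide then traps the isocyanate and thermal disrotatory 6π electrocyclisation closes the cis-fused cyclobutane and cyclohexadiene, whose two ring-fusion centres are relayed from the two existing centres through this reversible closure.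

Step 8
Reactants: 16 methyl (2E,4E)-hexa-2,4-dienoate (methyl sorbate)
Product: 17 methyl (2E,4E)-6-bromohexa-2,4-dienoate
Conditions: NBS, AIBN (cat.), PhCF3, 80 °C
Reagents that add atoms: N-bromosuccinimide, O=C1CCC(=O)N1Br
Why: Wohl–Ziegler bromination takes place at the terminal methyl group because hydrogen abstraction there gives the fully conjugated ester-stabilised radical, and bromine is delivered at the terminus that keeps the E,E-dienoate.

Step 9
Reactants: 15 tert-butyl N-[8-((E)-dec-8-enyl)bicyclo[4.2.0]octa-2,4-dien-7-yl]carbamate; 17 methyl (2E,4E)-6-bromohexa-2,4-dienoate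
Product: 18 methyl (2E,4E)-6-[N-(tert-butoxycarbonyl)-N-(8-((E)-dec-8-enyl)bicyclo[4.2.0]octa-2,4-dien-7-yl)amino]hexa-2,4-dienoate
Conditions: NaH, DMF, 0 °C to rt
Reagents that add atoms: none
Why: N-Alkylation of the carbamate sodium salt by SN2 displacement of the primary allylic bromide attaches the dienoate through an N–CH2 tether without affecting any stereocentre.

Step 10
Reactants: 18 methyl (2E,4E)-6-[N-(tert-butoxycarbonyl)-N-(8-((E)-dec-8-enyl)bicyclo[4.2.0]octa-2,4-dien-7-yl)amino]hexa-2,4-dienoate
Product: 19 N-Boc aza-tetracycle (the target skeleton with N-Boc inserted between the cyclobutane methine and the ring CH2)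
Conditions: toluene, BHT (cat.), 110 °C
Reagents that add atoms: none
Why: Thermal intramolecular Diels–Alder reaction closing a six-membered tether ring, in which the E,E-dienoate adds as the 4π partner to the proximal double bond of the cyclohexadiene on the only face the cyclobutane-borne tether can reach and through the exo transition state that keeps the diene away from the cyclohexadiene core, so that the four new stereocentres arise with the ester and the CH2N group cis (from the E,E geometry), ring A cis-fused and the aza ring trans-fused to the new cyclohexene, as known for CH2-linked dienes on this bicycle.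

Step 11
Reactants: 19 N-Boc aza-tetracycle
Product: 20 secondary amine (aza-tetracycle, N–H)
Conditions: TFA, CH2Cl2, 0 °C; aq NaHCO3
Reagents that add atoms: none
Why: Acidolysis of the tert-butyl carbamate (loss of 2-methylpropene and CO2) frees the secondary amine under conditions that should leave the β,γ-unsaturated ester and the three alkenes unchanged.

Step 12
Reactants: 20 secondary amine (aza-tetracycle, N–H)
Product: 22 CNP0133550.1 (target), via isodiazene 21 (not isolated)
Conditions: N-(benzyloxy)-N-(pivaloyloxy)-4-(trifluoromethyl)benzamide (1.3 equiv), THF (5 mM), 45 °C, 525 nm LED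
Reagents that add atoms: none
Why: Proposed new method: the amine attacks the anomeric amide at nitrogen with loss of pivalate, the resulting N-alkoxy-N-aminoamide collapses to benzyl 4-(trifluoromethyl)benzoate and isodiazene 21, and thermal or visible-light-induced (n→π* band) loss of N2 leaves a singlet 1,5-diradical whose carbon termini couple within the solvent cage. The closest known reaction type is the nitrogen deletion of cyclic secondary amines through isodiazenes (piperidine to cyclopentane, pyrrolidine to cyclobutane), established where one α-carbon is benzylic or ester-substituted, together with the photochemical N2 loss from persistent dialkyl 1,1-diazenes; the proposal extends it to a substrate with two unstabilised α-carbons, relying on high dilution against tetrazene formation and on the rigid tetracycle that holds the two radical centres within bonding distance. The cyclopentane closes by radical–radical recombination of the cyclobutane methine with the ring CH2, which is a contraction of the six-membered aza ring by extrusion of its nitrogen atom. No new stereocentre is formed: the methine can bond only on the face that gives the cis-fused bicyclo[3.2.0]heptane, so its configuration is retained, and the seven other centres are spectators. The selectivity needed is coupling over disproportionation by hydrogen transfer from the allylic ring-fusion C–H and over hydrazone tautomerisation, which the short lifetime of the singlet pair, the neutral medium and the absence of base (which also protects the β,γ-unsaturated ester) are expected to secure.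

**Compound list**

1 | dec-9-yn-1-ol | C#CCCCCCCCCO | starting material
2 | dec-8-yn-1-ol | CC#CCCCCCCCO | intermediate
3 | (E)-dec-8-en-1-ol | C/C=C/CCCCCCCO | intermediate
4 | (E)-10-bromodec-2-ene | C/C=C/CCCCCCCBr | intermediate
5 | cyclooctatetraene | C1=CC=CC=CC=C1 | starting material
6 | cyclooctatetraene oxide (meso, cis) | C1=C\C=C/[C@@H]2O[C@@H]2\C=C/1 | intermediate
7 | (E)-dec-8-enylmagnesium bromide | C/C=C/CCCCCCC[Mg]Br | intermediate
8 | bis[(E)-dec-8-enyl]zinc | C/C=C/CCCCCCC[Zn]CCCCCCC/C=C/C | intermediate
9 | (1R,4R)-4-[(E)-dec-8-enyl]cycloocta-2,5,7-trien-1-ol (OH and side chain trans, ring alkenes Z) | C/C=C/CCCCCCC[C@@H]1/C=C\C=C/[C@@H](O)/C=C\1 | intermediate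
10 | (1R,4R)-4-[(E)-dec-8-enyl]cycloocta-2,5,7-trienyl N-(trichloroacetyl)carbamate | C/C=C/CCCCCCC[C@@H]1/C=C\C=C/[C@@H](OC(=O)NC(=O)C(Cl)(Cl)Cl)/C=C\1 | intermediate
11 | (1R,4R)-4-[(E)-dec-8-enyl]cycloocta-2,5,7-trienyl carbamate | C/C=C/CCCCCCC[C@@H]1/C=C\C=C/[C@@H](OC(N)=O)/C=C\1 | intermediate
12 | (1R,4R)-4-[(E)-dec-8-enyl]cycloocta-2,5,7-trienyl cyanate | C/C=C/CCCCCCC[C@@H]1/C=C\C=C/[C@@H](OC#N)/C=C\1 | intermediate
13 | trans-8-[(E)-dec-8-enyl]cycloocta-2,4,6-trien-1-yl isocyanate | C/C=C/CCCCCCC[C@@H]1/C=C\C=C/C=C\[C@H]1N=C=O | intermediate
14 | tert-butyl N-[trans-8-((E)-dec-8-enyl)cycloocta-2,4,6-trien-1-yl]carbamate | C/C=C/CCCCCCC[C@@H]1/C=C\C=C/C=C\[C@H]1NC(=O)OC(C)(C)C | intermediate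
15 | tert-butyl N-[8-((E)-dec-8-enyl)bicyclo[4.2.0]octa-2,4-dien-7-yl]carbamate (cis-fused; NHBoc trans to side chain, cis to the six-membered ring) | C/C=C/CCCCCCC[C@@H]1[C@H]2C=CC=C[C@H]2[C@H]1NC(=O)OC(C)(C)C | intermediate
16 | methyl (2E,4E)-hexa-2,4-dienoate | C/C=C/C=C/C(=O)OC | starting material
17 | methyl (2E,4E)-6-bromohexa-2,4-dienoate | BrC/C=C/C=C/C(=O)OC | intermediate
18 | methyl (2E,4E)-6-[N-Boc-N-(8-((E)-dec-8-enyl)bicyclo[4.2.0]octa-2,4-dien-7-yl)amino]hexa-2,4-dienoate | C/C=C/CCCCCCC[C@@H]1[C@H]2C=CC=C[C@H]2[C@H]1N(C(=O)OC(C)(C)C)C/C=C/C=C/C(=O)OC | intermediate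
19 | N-Boc aza-tetracycle (target skeleton with N-Boc between the cyclobutane methine and the ring CH2; configuration at all eight carbons as in the target) | C/C=C/CCCCCCC[C@@H]1[C@H]2C=C[C@@H]3[C@@H]4[C@H]2[C@H]1N(C(=O)OC(C)(C)C)C[C@H]4C=C[C@H]3C(=O)OC | intermediate
20 | aza-tetracycle, secondary amine | C/C=C/CCCCCCC[C@@H]1[C@H]2C=C[C@@H]3[C@@H]4[C@H]2[C@H]1NC[C@H]4C=C[C@H]3C(=O)OC | intermediate
21 | isodiazene (1,1-diazene) of 20 | C/C=C/CCCCCCC[C@@H]1[C@H]2C=C[C@@H]3[C@@H]4[C@H]2[C@H]1[N+](=[N-])C[C@H]4C=C[C@H]3C(=O)OC | intermediate
22 | CNP0133550.1: methyl ester of the 4-5-6-6 tetracycle carrying the (E)-dec-8-enyl chain on the cyclobutane | C/C=C/CCCCCCC[C@@H]1[C@H]2C=C[C@@H]3[C@@H]4[C@H]2[C@H]1C[C@H]4C=C[C@H]3C(=O)OC | target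

**Step count and risks**

Total step count: 12. Longest linear sequence: 10 steps (steps 1, 2, 3, 5, 6, 7, 9, 10, 11, 12).

Steps most likely to fail:

Step 12 (proposed new method). The isodiazene has no radical-stabilising α-substituent, so it may lose N2 too slowly and instead dimerise to a tetrazene or tautomerise to a hydrazone; the diradical may also disproportionate by hydrogen transfer. The fallback gives the ring CH2 a removable ester so that the deletion falls into the established α-amino ester class; it sets out from 15 and returns at 22. Boc cleavage of 15 with TFA should give the primary amine F1. A Petasis borono-Mannich reaction of F1 with glyoxylic acid and methyl (2E,4E)-5-(pinacolboryl)penta-2,4-dienoate in hexafluoroisopropanol should give the amino acid F2 (both epimers at the new α-carbon serve). Esterification with tert-butyl acetate and HClO4 gives the tert-butyl ester F3, and the Diels–Alder reaction of step 10 then gives the pipecolate-type aza-tetracycle F4. Nitrogen deletion with the same anomeric amide now passes through an ester-stabilised radical and should give the cyclopentane tert-butyl ester F5. TFA liberates the acid F6, and Barton decarboxylation (oxalyl chloride, sodium 2-mercaptopyridine N-oxide, tert-butylthiol, light) gives 22.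

Step 10. The cycloaddition may stall, or the cyclohexadiene may add as the diene to the tethered alkene, because the carbamate rotamers and its bulk hold the dienoate away from the ring double bond; prolonged heating also invites hydrogen shifts in the cyclooctatriene valence isomer. The fallback reverses the order of steps 10 and 11; it sets out from 18 and returns at 20. TFA cleavage of 18 gives the acyclic secondary amine F7 as its trifluoroacetate, whose small, rotamer-free ammonium tether should cyclise in water or hexafluoroisopropanol at 60–80 °C; neutralisation gives 20 directly.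

Step 7. The doubly allylic C–O bond may ionise to a homotropylium-type cation in competition with the concerted [3,3] shift, which would scramble the position and face of nitrogen entry. The fallback uses that ionisation under metal control; it sets out from 9 and returns at 15. Methyl chloroformate and pyridine convert 9 into the allylic methyl carbonate F8. Zerovalent palladium catalysis (Pd(PPh3)4) with di-tert-butyl iminodicarbonate should deliver nitrogen with net retention (double inversion) at the allyl terminus that completes the conjugated triene, and after 6π electrocyclisation this gives the N,N-bis-Boc bicyclic amine F9. Mg(ClO4)2 in MeCN removes one Boc group and gives 15.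

**Further compounds**

F1 | step 12 | 8-[(E)-dec-8-enyl]bicyclo[4.2.0]octa-2,4-dien-7-amine (configuration as in 15) | C/C=C/CCCCCCC[C@@H]1[C@H]2C=CC=C[C@H]2[C@H]1N
F2 | step 12 | (3E,5E)-2-[(8-((E)-dec-8-enyl)bicyclo[4.2.0]octa-2,4-dien-7-yl)amino]-7-methoxy-7-oxohepta-3,5-dienoic acid (epimers at C-2) | C/C=C/CCCCCCC[C@@H]1[C@H]2C=CC=C[C@H]2[C@H]1NC(C(=O)O)/C=C/C=C/C(=O)OC
F3 | step 12 | tert-butyl ester of F2 | C/C=C/CCCCCCC[C@@H]1[C@H]2C=CC=C[C@H]2[C@H]1NC(C(=O)OC(C)(C)C)/C=C/C=C/C(=O)OC
F4 | step 12 | aza-tetracycle 20 carrying a tert-butoxycarbonyl group on the carbon between N and the cyclohexene ring fusion | C/C=C/CCCCCCC[C@@H]1[C@H]2C=C[C@@H]3[C@@H]4[C@H]2[C@H]1NC(C(=O)OC(C)(C)C)[C@H]4C=C[C@H]3C(=O)OC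
F5 | step 12 | target skeleton carrying a tert-butoxycarbonyl group on the cyclopentane CH2 carbon | C/C=C/CCCCCCC[C@@H]1[C@H]2C=C[C@@H]3[C@@H]4[C@H]2[C@H]1C(C(=O)OC(C)(C)C)[C@H]4C=C[C@H]3C(=O)OC
F6 | step 12 | carboxylic acid from F5 | C/C=C/CCCCCCC[C@@H]1[C@H]2C=C[C@@H]3[C@@H]4[C@H]2[C@H]1C(C(=O)O)[C@H]4C=C[C@H]3C(=O)OC
F7 | step 10 | methyl (2E,4E)-6-[(8-((E)-dec-8-enyl)bicyclo[4.2.0]octa-2,4-dien-7-yl)amino]hexa-2,4-dienoate | C/C=C/CCCCCCC[C@@H]1[C@H]2C=CC=C[C@H]2[C@H]1NC/C=C/C=C/C(=O)OC
F8 | step 7 | (1R,4R)-4-[(E)-dec-8-enyl]cycloocta-2,5,7-trienyl methyl carbonate | C/C=C/CCCCCCC[C@@H]1/C=C\C=C/[C@@H](OC(=O)OC)/C=C\1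
F9 | step 7 | di-tert-butyl N-[8-((E)-dec-8-enyl)bicyclo[4.2.0]octa-2,4-dien-7-yl]iminodicarbonate (configuration as in 15) | C/C=C/CCCCCCC[C@@H]1[C@H]2C=CC=C[C@H]2[C@H]1N(C(=O)OC(C)(C)C)C(=O)OC(C)(C)C
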